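**Plan**
1. Retrosynthesis: the two acetates and the O16–C15 bond of ring D (alkynol cycloisomerisation) come off first. The C7–C8 bond of ring B is cut next, because the C7 ketone beside the C8 tertiary carbinol (an α-ketol inside ring B) is the mark of a crossed aldehyde–ketone benzoin. The 7,8-seco keto aldehyde is the ozonolysis product of a 7-ene.
2. Earlier cuts: O9–C13 (ring C, epoxide opening), C11–C12 (spiro-epoxide plus methallyl alcohol dianion), C8–C17 (enol triflate coupling), C9–O (enolate hydroxylation), C9–C10 and C4–C5 (cationic bicyclisation), C6–C7 (acetoacetate dianion), C3=C4 (Z-olefination).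
3. Forward: linear C14 chain → rings A and B in one cationic cascade → C17, 9α-O and ring C added → ring B cut at C7=C8 and re-closed through C7–C8 by the carbene → C8 acetate, ring D, C19 acetate.
4. Stereochemistry: the first Sharpless epoxidation fixes the epoxide, and the chair–chair fold relays it to C4 (Z-CH2O arm axial = C19), C5 and C10. C9 comes from α-face enolate hydroxylation, C13 from a second Sharpless epoxidation with invertive 5-exo opening, and C8 from the chair transition state of the benzoin closure.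

Key step: step 22

Remark: atom numbers follow the labdane skeleton (C1–C20); geranyl chloride serves as the C10 unit because its allylic chloride survives the hydride reduction of step 3 and is itself the leaving group of step 6.

**Step 1**
Reactants: 1 geranyl chloride
Product: 2 (4E)-6-chloro-4-methylhex-4-enal
Conditions: O3 (1.0 equiv), pyridine (3 equiv), CH2Cl2, −78 °C
Reagents that add atoms: ozone, [O-][O+]=O
Why: Chemoselective ozonolysis, in which the electron-rich 6,7-alkene is cleaved while the 2,3-alkene is deactivated by the allylic chloride, and pyridine breaks down the carbonyl oxide so that the aldehyde forms without a reductive work-up.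

**Step 2**
Reactants: 2 (4E)-6-chloro-4-methylhex-4-enal; 3 methyl 2-[bis(2,2,2-trifluoroethoxy)phosphoryl]propanoate
Product: 5 methyl (2Z,6E)-8-chloro-2,6-dimethylocta-2,6-dienoate, via potassium phosphonate carbanion 4 (not isolated)
Conditions: 3, KN(SiMe3)2, 18-crown-6, THF, −78 °C; then 2, −78 °C
Reagents that add atoms: none
Why: Still–Gennari olefination, whose electron-poor bis(trifluoroethyl) phosphonate eliminates from the kinetic adduct and should therefore give the (2Z)-2-methyl enoate that places the future C19 cis to the chain, the allylic chloride being inert at −78 °C.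

**Step 3**
Reactants: 5 methyl (2Z,6E)-8-chloro-2,6-dimethylocta-2,6-dienoate
Product: 6 (2Z,6E)-8-chloro-2,6-dimethylocta-2,6-dien-1-ol
Conditions: i-Bu2AlH (2.3 equiv), CH2Cl2, −78 °C; aq potassium sodium tartrate work-up
Reagents that add atoms: none
Why: 1,2-Reduction of a conjugated ester with diisobutylaluminium hydride, which should stop at the allylic alcohol without touching the alkene geometry or the allylic chloride.

**Step 4**
Reactants: 6 (2Z,6E)-8-chloro-2,6-dimethylocta-2,6-dien-1-ol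
Product: 7 [(2R,3S)-3-[(3E)-5-chloro-3-methylpent-3-en-1-yl]-2-methyloxiran-2-yl]methanol
Conditions: Ti(OiPr)4 (10 mol %), D-(−)-diethyl tartrate (12 mol %), t-BuOOH (2 equiv), 4 Å molecular sieves, CH2Cl2, −20 °C
Reagents that add atoms: tert-butyl hydroperoxide, CC(C)(C)OO
Why: Sharpless asymmetric epoxidation, in which the hydroxyl directs the titanium tartrate peroxide to the allylic alkene only and D-(−)-tartrate should deliver oxygen to the face that gives the (2R,3S)-epoxide, the two centres that later fix C3 and the absolute sense of the decalin fold.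

**Step 5**
Reactants: 7 [(2R,3S)-3-[(3E)-5-chloro-3-methylpent-3-en-1-yl]-2-methyloxiran-2-yl]methanol
Product: 8 tert-butyl{[(2R,3S)-3-[(3E)-5-chloro-3-methylpent-3-en-1-yl]-2-methyloxiran-2-yl]methoxy}diphenylsilane
Conditions: t-BuPh2SiCl, imidazole, CH2Cl2, 0 °C
Reagents that add atoms: tert-butyl(chloro)diphenylsilane, CC(C)(C)[Si](Cl)(c1ccccc1)c1ccccc1
Why: Silyl ether formation, giving an O19 protecting group that is bulky and weakly Lewis basic, so that it should neither chelate the Lewis acid of step 7 nor be lost before step 24.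

**Step 6**
Reactants: 8 tert-butyl{[(2R,3S)-3-[(3E)-5-chloro-3-methylpent-3-en-1-yl]-2-methyloxiran-2-yl]methoxy}diphenylsilane; 9 methyl acetoacetate
Product: 11 methyl (6E)-9-[(2S,3R)-3-(tert-butyldiphenylsilyloxymethyl)-3-methyloxiran-2-yl]-7-methyl-3-oxonon-6-enoate, via dilithium dianion of methyl acetoacetate 10 (not isolated)
Conditions: 9, LiN(i-Pr)2 (2.1 equiv), THF, 0 °C; then 8, 0 °C → rt; aq NH4Cl
Reagents that add atoms: none
Why: γ-Alkylation of an acetoacetate dianion, whose terminal carbanion is the more nucleophilic site and displaces the primary allylic chloride by SN2 while the trisubstituted epoxide stays intact.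

**Step 7**
Reactants: 11 methyl (6E)-9-[(2S,3R)-3-(tert-butyldiphenylsilyloxymethyl)-3-methyloxiran-2-yl]-7-methyl-3-oxonon-6-enoate
Product: 12 methyl 19-(tert-butyldiphenylsilyloxy)-3β-hydroxy-8-oxo-12,13,14,15,16,17-hexanorlabdan-11-oate
Conditions: SnCl4 (2 equiv), CH2Cl2, −78 °C
Reagents that add atoms: none
Why: Epoxide-initiated cationic polyene bicyclisation, in which the Lewis acid opens the epoxide at the tertiary C4 with backside attack by the 5(10)-alkene and the tin-bound β-keto ester enol terminates through carbon in a chair–chair fold, so that the Z-derived CH2OSi arm should end axial on C4 (C19), the E-alkene should give the trans ring fusion (5α-H and 10β-Me), the ester should sit equatorial on C9 and the S-configured epoxide CH carbon (future C3) should decide the absolute configuration.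

**Step 8**
Reactants: 12 methyl 19-(tert-butyldiphenylsilyloxy)-3β-hydroxy-8-oxo-12,13,14,15,16,17-hexanorlabdan-11-oate
Product: 13 methyl 19-(tert-butyldiphenylsilyloxy)-3β-[(imidazol-1-ylcarbonothioyl)oxy]-8-oxo-12,13,14,15,16,17-hexanorlabdan-11-oate
Conditions: 1,1'-thiocarbonyldiimidazole, DMAP (cat.), ClCH2CH2Cl, 70 °C
Reagents that add atoms: 1,1'-thiocarbonyldiimidazole, S=C(n1ccnc1)n1ccnc1
Why: Thioacylation of the secondary alcohol, the first half of a Barton–McCombie deoxygenation, which is routine for hindered 3β-hydroxyls next to a quaternary C4.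

**Step 9**
Reactants: 13 methyl 19-(tert-butyldiphenylsilyloxy)-3β-[(imidazol-1-ylcarbonothioyl)oxy]-8-oxo-12,13,14,15,16,17-hexanorlabdan-11-oate
Product: 14 methyl 19-(tert-butyldiphenylsilyloxy)-8-oxo-12,13,14,15,16,17-hexanorlabdan-11-oate
Conditions: Bu3SnH, AIBN (cat.), toluene, 100 °C
Reagents that add atoms: none
Why: Barton–McCombie radical deoxygenation, in which the stannyl radical adds to sulfur and the secondary C3 radical released by β-scission abstracts hydrogen from the stannane, erasing the hydroxyl left by the epoxide trigger.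

**Step 10**
Reactants: 14 methyl 19-(tert-butyldiphenylsilyloxy)-8-oxo-12,13,14,15,16,17-hexanorlabdan-11-oate
Product: 17 methyl 19-(tert-butyldiphenylsilyloxy)-8-oxo-9α-(trimethylsilyloxy)-12,13,14,15,16,17-hexanorlabdan-11-oate, via potassium C9 enolate 15 (not isolated), via potassium 9α-alkoxide 16 (not isolated)
Conditions: KN(SiMe3)2, THF, −78 °C; 2-(phenylsulfonyl)-3-phenyloxaziridine, −78 °C; then Me3SiCl, −78 → 0 °C
Reagents that add atoms: 2-(phenylsulfonyl)-3-phenyloxaziridine, O=S(=O)(c1ccccc1)N1OC1c1ccccc1; chlorotrimethylsilane, C[Si](C)(C)Cl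
Why: Electrophilic hydroxylation of a β-keto ester enolate by an N-sulfonyloxaziridine, where oxygen should arrive at C9 on the α-face anti to the axial C10 methyl so that the 9α-oxygen is set with the ester left β, and the alkoxide is silylated in the same flask so that the later enolisation cannot set off an α-ketol shift.

**Step 11**
Reactants: 17 methyl 19-(tert-butyldiphenylsilyloxy)-8-oxo-9α-(trimethylsilyloxy)-12,13,14,15,16,17-hexanorlabdan-11-oate
Product: 19 methyl 19-(tert-butyldiphenylsilyloxy)-8-(trifluoromethylsulfonyloxy)-9α-(trimethylsilyloxy)-12,13,14,15,16,17-hexanorlabd-7-en-11-oate, via potassium 7-en-8-olate 18 (not isolated)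
Conditions: KN(SiMe3)2, THF, −78 °C; PhNTf2, −78 → 0 °C
Reagents that add atoms: N-phenylbis(trifluoromethanesulfonimide), O=S(=O)(N(c1ccccc1)S(=O)(=O)C(F)(F)F)C(F)(F)F
Why: Enol triflate formation, regiospecific because C9 is quaternary and the ketone can therefore enolise only toward C7.

**Step 12**
Reactants: 19 methyl 19-(tert-butyldiphenylsilyloxy)-8-(trifluoromethylsulfonyloxy)-9α-(trimethylsilyloxy)-12,13,14,15,16,17-hexanorlabd-7-en-11-oate
Product: 20 methyl 19-(tert-butyldiphenylsilyloxy)-9α-(trimethylsilyloxy)-12,13,14,15,16-pentanorlabd-7-en-11-oate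
Conditions: MeMgBr, Fe(acac)3 (5 mol %), THF/N-methylpyrrolidone, −30 °C
Reagents that add atoms: methylmagnesium bromide, C[Mg]Br
Why: Iron-catalysed cross-coupling of an alkenyl triflate with a Grignard reagent, fast enough at −30 °C that the hindered methyl ester and both silyl ethers should survive while C17 is attached to C8.

**Step 13**
Reactants: 20 methyl 19-(tert-butyldiphenylsilyloxy)-9α-(trimethylsilyloxy)-12,13,14,15,16-pentanorlabd-7-en-11-oate
Product: 22 19-(tert-butyldiphenylsilyloxy)-12,13,14,15,16-pentanorlabd-7-ene-9α,11-diol, via 9-O-trimethylsilyl primary alcohol 21 (not isolated)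
Conditions: LiAlH4, THF, 0 °C → rt; aq potassium sodium tartrate work-up; then K2CO3, MeOH, rt
Reagents that add atoms: none
Why: Hydride reduction of the ester to the C11 primary alcohol followed by mild basic methanolysis of the trimethylsilyl ether, which avoids the acid that could ionise the tertiary allylic 9-ol.

**Step 14**
Reactants: 22 19-(tert-butyldiphenylsilyloxy)-12,13,14,15,16-pentanorlabd-7-ene-9α,11-diol
Product: 24 19-(tert-butyldiphenylsilyloxy)-9α,11-epoxy-12,13,14,15,16-pentanorlabd-7-ene, via C11 monotosylate 23 (not isolated)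
Conditions: NaH (2.5 equiv), 1-(p-tolylsulfonyl)imidazole, THF, 0 °C → rt
Reagents that add atoms: none
Why: One-flask sulfonylation of the primary hydroxyl and intramolecular Williamson closure (3-exo-tet) by the tertiary alkoxide, which keeps the C9–O bond and hence the 9α-oxygen.

**Step 15**
Reactants: 24 19-(tert-butyldiphenylsilyloxy)-9α,11-epoxy-12,13,14,15,16-pentanorlabd-7-ene; 25 2-methylprop-2-en-1-ol
Product: 27 19-(tert-butyldiphenylsilyloxy)-15-norlabda-7,13(14)-diene-9α,16-diol, via dilithium dianion of 2-methylprop-2-en-1-ol 26 (not isolated)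
Conditions: 25, n-BuLi (2.2 equiv), Me2NCH2CH2NMe2, Et2O, 0 °C → rt; then 24, −78 °C → rt; H2O
Reagents that add atoms: none
Why: Epoxide opening by an allylic organolithium, which can attack only the methylene C11 because C9 is fully substituted, so that the C,O-dianion should deliver C12, C13, C14 and C16 as a 2-substituted allylic alcohol and return the 9α-hydroxyl.

**Step 16**
Reactants: 27 19-(tert-butyldiphenylsilyloxy)-15-norlabda-7,13(14)-diene-9α,16-diol
Product: 28 (13R)-19-(tert-butyldiphenylsilyloxy)-13,14-epoxy-15-norlabd-7-ene-9α,16-diol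
Conditions: Ti(OiPr)4 (10 mol %), D-(−)-diethyl tartrate (12 mol %), t-BuOOH (1.2 equiv), 4 Å molecular sieves, CH2Cl2, −25 °C
Reagents that add atoms: tert-butyl hydroperoxide, CC(C)(C)OO
Why: Sharpless asymmetric epoxidation of a 2-substituted allylic alcohol, a reagent-controlled step in which D-(−)-tartrate should give the (13R)-epoxide and the primary allylic alcohol should react far faster than the hindered tertiary 9-ol beside the 7-ene.

**Step 17**
Reactants: 28 (13R)-19-(tert-butyldiphenylsilyloxy)-13,14-epoxy-15-norlabd-7-ene-9α,16-diol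
Product: 29 (13S)-16,19-bis(tert-butyldiphenylsilyloxy)-13,14-epoxy-15-norlabd-7-en-9α-ol
Conditions: t-BuPh2SiCl, imidazole, CH2Cl2, 0 °C
Reagents that add atoms: tert-butyl(chloro)diphenylsilane, CC(C)(C)[Si](Cl)(c1ccccc1)c1ccccc1
Why: Selective silylation of the primary hydroxyl, which labels the original hydroxymethyl arm as C16 before ring closure so that the two CH2O arms on C13 stay distinguishable (the descriptor changes only through the priority rules).

**Step 18**
Reactants: 29 (13S)-16,19-bis(tert-butyldiphenylsilyloxy)-13,14-epoxy-15-norlabd-7-en-9α-ol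
Product: 30 (13R)-16,19-bis(tert-butyldiphenylsilyloxy)-9α,13-epoxy-15-norlabd-7-en-14-ol
Conditions: camphorsulfonic acid (5 mol %), CH2Cl2, −20 → 0 °C
Reagents that add atoms: none
Why: Acid-catalysed 5-exo-tet epoxide opening, in which the 9α-hydroxyl attacks the tertiary epoxide carbon from the back and so closes ring C with inversion, carrying the epoxide configuration into C13 and freeing the hydroxymethyl that becomes C14.

**Step 19**
Reactants: 30 (13R)-16,19-bis(tert-butyldiphenylsilyloxy)-9α,13-epoxy-15-norlabd-7-en-14-ol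
Product: 31 (13S)-16,19-bis(tert-butyldiphenylsilyloxy)-9α,13-epoxy-15-norlabd-7-en-14-al
Conditions: Dess–Martin periodinane, NaHCO3, CH2Cl2, rt
Reagents that add atoms: none
Why: Dess–Martin oxidation of a primary alcohol under buffered conditions, giving an aldehyde on the quaternary C13 that has no α-hydrogen and therefore cannot epimerise.

**Step 20**
Reactants: 31 (13S)-16,19-bis(tert-butyldiphenylsilyloxy)-9α,13-epoxy-15-norlabd-7-en-14-al
Product: 32 (13R)-16,19-bis(tert-butyldiphenylsilyloxy)-9α,13-epoxylabd-7-en-14-yne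
Conditions: dimethyl (1-diazo-2-oxopropyl)phosphonate, K2CO3, MeOH, 0 °C → rt
Reagents that add atoms: dimethyl (1-diazo-2-oxopropyl)phosphonate, COP(=O)(OC)C(=[N+]=[N-])C(C)=O
Why: Seyferth–Gilbert homologation in its Ohira–Bestmann form, in which the diazomethylphosphonate anion made by methanolysis adds to the aldehyde and the alkylidene carbene rearranges to the terminal alkyne, adding C15 under conditions that spare both silyl ethers.

**Step 21**
Reactants: 32 (13R)-16,19-bis(tert-butyldiphenylsilyloxy)-9α,13-epoxylabd-7-en-14-yne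
Product: 33 (13R)-16,19-bis(tert-butyldiphenylsilyloxy)-9α,13-epoxy-8-oxo-7,8-secolabd-14-yn-7-al
Conditions: O3, pyridine (3 equiv), CH2Cl2, −78 °C, stopped when 32 is consumed
Reagents that add atoms: ozone, [O-][O+]=O
Why: Ozonolysis of the electron-rich trisubstituted 7-ene, which reacts with ozone far faster than the terminal alkyne or the phenyl rings, cuts C7–C8 and unveils the C7 aldehyde and the C8 methyl ketone on C9.

**Step 22**
Reactants: 33 (13R)-16,19-bis(tert-butyldiphenylsilyloxy)-9α,13-epoxy-8-oxo-7,8-secolabd-14-yn-7-al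
Product: 34 (13R)-16,19-bis(tert-butyldiphenylsilyloxy)-9α,13-epoxy-8β-hydroxylabd-14-yn-7-one
Conditions: 2-(pentafluorophenyl)-6,7-dihydro-5H-pyrrolo[2,1-c][1,2,4]triazol-2-ium tetrafluoroborate (20 mol %), Et3N (30 mol %), CH2Cl2 (0.02 M), 40 °C
Reagents that add atoms: none
Why: Et3N frees the triazolylidene, which adds to the C7 aldehyde; proton transfer gives the Breslow intermediate, whose nucleophilic C7 attacks the C8 methyl ketone, and collapse of the alkoxide releases the carbene and the α-ketol. The closest known reaction type is the intramolecular crossed aldehyde–ketone benzoin that forms six-membered tertiary α-ketols. Ring B closes in a 6-exo-trig mode through the new C7–C8 bond. The only new stereocentre, C8, is set by the ring: in the chair transition state the acetyl methyl stays equatorial, away from the axial C10 methyl, and the ketone oxygen sits axial within hydrogen-bonding reach of the enaminol OH, so the hydroxyl should end 8β and C17 8α. The step needs the aldehyde to act only as donor and the ketone only as acceptor without aldol side reactions; only the aldehyde can form the acyl anion equivalent, the ketone is activated by the α-ether oxygen at C9 and cannot enolise toward the quaternary C9, the amine base is too weak to drive aldol closure at a useful rate, and high dilution disfavours aldehyde dimerisation.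

**Step 23**
Reactants: 34 (13R)-16,19-bis(tert-butyldiphenylsilyloxy)-9α,13-epoxy-8β-hydroxylabd-14-yn-7-one
Product: 35 (13R)-8β-acetoxy-16,19-bis(tert-butyldiphenylsilyloxy)-9α,13-epoxylabd-14-yn-7-one
Conditions: Ac2O, Sc(OTf)3 (5 mol %), MeCN, −20 °C
Reagents that add atoms: acetic anhydride, CC(=O)OC(C)=O
Why: Lewis-acid-catalysed acylation, strong enough to esterify the hindered tertiary axial 8β-hydroxyl at low temperature while the robust diphenylsilyl ethers, the alkyne and the spiro ether should be left alone.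

**Step 24**
Reactants: 35 (13R)-8β-acetoxy-16,19-bis(tert-butyldiphenylsilyloxy)-9α,13-epoxylabd-14-yn-7-one
Product: 36 (13R)-8β-acetoxy-9α,13-epoxy-16,19-dihydroxylabd-14-yn-7-one
Conditions: Bu4NF, AcOH (1:1), THF, rt → 40 °C
Reagents that add atoms: none
Why: Fluoride-induced desilylation of both silyl ethers, buffered with acetic acid so that the α-acetoxy ketone is neither enolised nor subject to acyl migration.

**Step 25**
Reactants: 36 (13R)-8β-acetoxy-9α,13-epoxy-16,19-dihydroxylabd-14-yn-7-one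
Product: 37 (13R)-8β-acetoxy-9α,13:15,16-diepoxy-19-hydroxylabd-14-en-7-one
Conditions: Mo(CO)6 (25 mol %), Et3N, Et2O, hν (350 nm), rt
Reagents that add atoms: none
Why: Molybdenum-carbonyl-catalysed alkynol cycloisomerisation, in which the terminal alkyne becomes a molybdenum vinylidene whose electrophilic C15 is captured by the homopropargylic C16 hydroxyl (endo mode) to close the 2,3-dihydrofuran ring D, the distant C19 hydroxyl being unable to reach it.

**Step 26**
Reactants: 37 (13R)-8β-acetoxy-9α,13:15,16-diepoxy-19-hydroxylabd-14-en-7-one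
Product: 38 (13R)-8β,19-diacetoxy-9α,13:15,16-diepoxylabd-14-en-7-one
Conditions: Ac2O, pyridine, DMAP (cat.), CH2Cl2, 0 °C → rt
Reagents that add atoms: acetic anhydride, CC(=O)OC(C)=O
Why: Nucleophile-catalysed acetylation of the remaining primary C19 hydroxyl under basic conditions that the acid-labile enol ether of ring D tolerates.

**Compound list**
1 | geranyl chloride, (2E)-1-chloro-3,7-dimethylocta-2,6-diene | CC(C)=CCC/C(C)=C/CCl | starting material
2 | (4E)-6-chloro-4-methylhex-4-enal | O=CCC/C(C)=C/CCl | intermediate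
3 | methyl 2-[bis(2,2,2-trifluoroethoxy)phosphoryl]propanoate | COC(=O)C(C)P(=O)(OCC(F)(F)F)OCC(F)(F)F | starting material
4 | potassium salt of the α-carbanion of 3 | [K+].COC(=O)[C-](C)P(=O)(OCC(F)(F)F)OCC(F)(F)F | intermediate
5 | methyl (2Z,6E)-8-chloro-2,6-dimethylocta-2,6-dienoate | COC(=O)/C(C)=C\CC/C(C)=C/CCl | intermediate
6 | (2Z,6E)-8-chloro-2,6-dimethylocta-2,6-dien-1-ol | OC/C(C)=C\CC/C(C)=C/CCl | intermediate
7 | [(2R,3S)-3-[(3E)-5-chloro-3-methylpent-3-en-1-yl]-2-methyloxiran-2-yl]methanol (CH2OH and chain cis on the oxirane) | OC[C@@]1(C)O[C@H]1CC/C(C)=C/CCl | intermediate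
8 | tert-butyl{[(2R,3S)-3-[(3E)-5-chloro-3-methylpent-3-en-1-yl]-2-methyloxiran-2-yl]methoxy}diphenylsilane | CC(C)(C)[Si](c1ccccc1)(c1ccccc1)OC[C@@]1(C)O[C@H]1CC/C(C)=C/CCl | intermediate
9 | methyl acetoacetate | COC(=O)CC(C)=O | starting material
10 | dilithium dianion of methyl acetoacetate | [Li+].[Li+].COC(=O)[CH-]C(=O)[CH2-] | intermediate
11 | methyl (6E)-9-[(2S,3R)-3-(tert-butyldiphenylsilyloxymethyl)-3-methyloxiran-2-yl]-7-methyl-3-oxonon-6-enoate | CC(C)(C)[Si](c1ccccc1)(c1ccccc1)OC[C@@]1(C)O[C@H]1CC/C(C)=C/CCC(=O)CC(=O)OC | intermediate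
12 | methyl 19-(tert-butyldiphenylsilyloxy)-3β-hydroxy-8-oxo-12,13,14,15,16,17-hexanorlabdan-11-oate (trans-decalin; 4α-Me, 4β-CH2OSi, 5α-H, 10β-Me, 9β-CO2Me) | CC(C)(C)[Si](c1ccccc1)(c1ccccc1)OC[C@@]1(C)[C@@H](O)CC[C@@]2(C)[C@H]1CCC(=O)[C@@H]2C(=O)OC | intermediate
13 | methyl 19-(tert-butyldiphenylsilyloxy)-3β-[(imidazol-1-ylcarbonothioyl)oxy]-8-oxo-12,13,14,15,16,17-hexanorlabdan-11-oate | CC(C)(C)[Si](c1ccccc1)(c1ccccc1)OC[C@@]1(C)[C@@H](OC(=S)n3ccnc3)CC[C@@]2(C)[C@H]1CCC(=O)[C@@H]2C(=O)OC | intermediate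
14 | methyl 19-(tert-butyldiphenylsilyloxy)-8-oxo-12,13,14,15,16,17-hexanorlabdan-11-oate | CC(C)(C)[Si](c1ccccc1)(c1ccccc1)OC[C@@]1(C)CCC[C@@]2(C)[C@H]1CCC(=O)[C@@H]2C(=O)OC | intermediate
15 | potassium C9 enolate (8-en-8-olate) of 14 | [K+].CC(C)(C)[Si](c1ccccc1)(c1ccccc1)OC[C@@]1(C)CCC[C@@]2(C)[C@H]1CCC([O-])=C2C(=O)OC | intermediate
16 | potassium 9α-alkoxide of methyl 19-(tert-butyldiphenylsilyloxy)-9α-hydroxy-8-oxo-12,13,14,15,16,17-hexanorlabdan-11-oate | [K+].CC(C)(C)[Si](c1ccccc1)(c1ccccc1)OC[C@@]1(C)CCC[C@@]2(C)[C@H]1CCC(=O)[C@]2([O-])C(=O)OC | intermediate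
17 | methyl 19-(tert-butyldiphenylsilyloxy)-8-oxo-9α-(trimethylsilyloxy)-12,13,14,15,16,17-hexanorlabdan-11-oate | CC(C)(C)[Si](c1ccccc1)(c1ccccc1)OC[C@@]1(C)CCC[C@@]2(C)[C@H]1CCC(=O)[C@]2(O[Si](C)(C)C)C(=O)OC | intermediate
18 | potassium 7-en-8-olate of 17 | [K+].CC(C)(C)[Si](c1ccccc1)(c1ccccc1)OC[C@@]1(C)CCC[C@@]2(C)[C@H]1CC=C([O-])[C@]2(O[Si](C)(C)C)C(=O)OC | intermediate
19 | methyl 19-(tert-butyldiphenylsilyloxy)-8-(trifluoromethylsulfonyloxy)-9α-(trimethylsilyloxy)-12,13,14,15,16,17-hexanorlabd-7-en-11-oate | CC(C)(C)[Si](c1ccccc1)(c1ccccc1)OC[C@@]1(C)CCC[C@@]2(C)[C@H]1CC=C(OS(=O)(=O)C(F)(F)F)[C@]2(O[Si](C)(C)C)C(=O)OC | intermediate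
20 | methyl 19-(tert-butyldiphenylsilyloxy)-9α-(trimethylsilyloxy)-12,13,14,15,16-pentanorlabd-7-en-11-oate | CC(C)(C)[Si](c1ccccc1)(c1ccccc1)OC[C@@]1(C)CCC[C@@]2(C)[C@H]1CC=C(C)[C@]2(O[Si](C)(C)C)C(=O)OC | intermediate
21 | 19-(tert-butyldiphenylsilyloxy)-9α-(trimethylsilyloxy)-12,13,14,15,16-pentanorlabd-7-en-11-ol | CC(C)(C)[Si](c1ccccc1)(c1ccccc1)OC[C@@]1(C)CCC[C@@]2(C)[C@H]1CC=C(C)[C@]2(O[Si](C)(C)C)CO | intermediate
22 | 19-(tert-butyldiphenylsilyloxy)-12,13,14,15,16-pentanorlabd-7-ene-9α,11-diol | CC(C)(C)[Si](c1ccccc1)(c1ccccc1)OC[C@@]1(C)CCC[C@@]2(C)[C@H]1CC=C(C)[C@]2(O)CO | intermediate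
23 | 11-O-(p-tolylsulfonyl) derivative of 22 | CC(C)(C)[Si](c1ccccc1)(c1ccccc1)OC[C@@]1(C)CCC[C@@]2(C)[C@H]1CC=C(C)[C@]2(O)COS(=O)(=O)c1ccc(C)cc1 | intermediate
24 | 19-(tert-butyldiphenylsilyloxy)-9α,11-epoxy-12,13,14,15,16-pentanorlabd-7-ene (spiro-oxirane, O on the α-face) | CC(C)(C)[Si](c1ccccc1)(c1ccccc1)OC[C@@]1(C)CCC[C@@]2(C)[C@H]1CC=C(C)[C@]21CO1 | intermediate
25 | 2-methylprop-2-en-1-ol | CC(=C)CO | starting material
26 | dilithium C,O-dianion of 2-methylprop-2-en-1-ol | [Li+].[Li+].[CH2-]C(=C)C[O-] | intermediate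
27 | 19-(tert-butyldiphenylsilyloxy)-15-norlabda-7,13(14)-diene-9α,16-diol | CC(C)(C)[Si](c1ccccc1)(c1ccccc1)OC[C@@]1(C)CCC[C@@]2(C)[C@H]1CC=C(C)[C@]2(O)CCC(=C)CO | intermediate
28 | (13R)-19-(tert-butyldiphenylsilyloxy)-13,14-epoxy-15-norlabd-7-ene-9α,16-diol | CC(C)(C)[Si](c1ccccc1)(c1ccccc1)OC[C@@]1(C)CCC[C@@]2(C)[C@H]1CC=C(C)[C@]2(O)CC[C@@]1(CO)CO1 | intermediate
29 | (13S)-16,19-bis(tert-butyldiphenylsilyloxy)-13,14-epoxy-15-norlabd-7-en-9α-ol | CC(C)(C)[Si](c1ccccc1)(c1ccccc1)OC[C@@]1(C)CCC[C@@]2(C)[C@H]1CC=C(C)[C@]2(O)CC[C@@]1(CO[Si](c2ccccc2)(c2ccccc2)C(C)(C)C)CO1 | intermediate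
30 | (13R)-16,19-bis(tert-butyldiphenylsilyloxy)-9α,13-epoxy-15-norlabd-7-en-14-ol | CC(C)(C)[Si](c1ccccc1)(c1ccccc1)OC[C@@]1(C)CCC[C@@]2(C)[C@H]1CC=C(C)[C@]21CC[C@](CO[Si](c2ccccc2)(c2ccccc2)C(C)(C)C)(CO)O1 | intermediate
31 | (13S)-16,19-bis(tert-butyldiphenylsilyloxy)-9α,13-epoxy-15-norlabd-7-en-14-al | CC(C)(C)[Si](c1ccccc1)(c1ccccc1)OC[C@@]1(C)CCC[C@@]2(C)[C@H]1CC=C(C)[C@]21CC[C@](CO[Si](c2ccccc2)(c2ccccc2)C(C)(C)C)(C=O)O1 | intermediate
32 | (13R)-16,19-bis(tert-butyldiphenylsilyloxy)-9α,13-epoxylabd-7-en-14-yne | CC(C)(C)[Si](c1ccccc1)(c1ccccc1)OC[C@@]1(C)CCC[C@@]2(C)[C@H]1CC=C(C)[C@]21CC[C@](CO[Si](c2ccccc2)(c2ccccc2)C(C)(C)C)(C#C)O1 | intermediate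
33 | (13R)-16,19-bis(tert-butyldiphenylsilyloxy)-9α,13-epoxy-8-oxo-7,8-secolabd-14-yn-7-al | CC(C)(C)[Si](c1ccccc1)(c1ccccc1)OC[C@@]1(C)CCC[C@@](C)([C@H]1CC=O)[C@]1(C(C)=O)CC[C@](CO[Si](c2ccccc2)(c2ccccc2)C(C)(C)C)(C#C)O1 | intermediate
34 | (13R)-16,19-bis(tert-butyldiphenylsilyloxy)-9α,13-epoxy-8β-hydroxylabd-14-yn-7-one | CC(C)(C)[Si](c1ccccc1)(c1ccccc1)OC[C@@]1(C)CCC[C@@]2(C)[C@H]1CC(=O)[C@](C)(O)[C@]21CC[C@](CO[Si](c2ccccc2)(c2ccccc2)C(C)(C)C)(C#C)O1 | intermediate
35 | (13R)-8β-acetoxy-16,19-bis(tert-butyldiphenylsilyloxy)-9α,13-epoxylabd-14-yn-7-one | CC(C)(C)[Si](c1ccccc1)(c1ccccc1)OC[C@@]1(C)CCC[C@@]2(C)[C@H]1CC(=O)[C@](C)(OC(C)=O)[C@]21CC[C@](CO[Si](c2ccccc2)(c2ccccc2)C(C)(C)C)(C#C)O1 | intermediate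
36 | (13R)-8β-acetoxy-9α,13-epoxy-16,19-dihydroxylabd-14-yn-7-one | OC[C@@]1(C)CCC[C@@]2(C)[C@H]1CC(=O)[C@](C)(OC(C)=O)[C@]21CC[C@](CO)(C#C)O1 | intermediate
37 | (13R)-8β-acetoxy-9α,13:15,16-diepoxy-19-hydroxylabd-14-en-7-one | OC[C@@]1(C)CCC[C@@]2(C)[C@H]1CC(=O)[C@](C)(OC(C)=O)[C@]21CC[C@]2(C=COC2)O1 | intermediate
38 | (13R)-8β,19-diacetoxy-9α,13:15,16-diepoxylabd-14-en-7-one (CNP0351241.1) | CC(=O)OC[C@@]1(C)CCC[C@@]2(C)[C@H]1CC(=O)[C@](C)(OC(C)=O)[C@]21CC[C@]2(C=COC2)O1 | target

Total step count: 26. Longest linear sequence: 26 steps (1 → 38).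

**Steps most likely to fail**

Step 7. The cationic cascade may stop after ring A by proton loss, may be terminated by the enol oxygen instead of carbon, or the epoxide may rearrange by hydride shift before the alkene engages. The fallback sets out from 11 and returns at 12. O-silylation of the β-keto ester (t-BuMe2SiCl, Et3N, DMAP, CH2Cl2) gives the silyl enol ether methyl (6E)-3-(tert-butyldimethylsilyloxy)-9-[(2S,3R)-3-(tert-butyldiphenylsilyloxymethyl)-3-methyloxiran-2-yl]-7-methylnona-2,6-dienoate F1. Its cyclisation with MeAlCl2 in CH2Cl2 at −94 °C uses an enol silane as a Mukaiyama-type terminating nucleophile, which reacts through carbon only. Hydrolytic loss of the silyl group on work-up gives 12.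

Step 22. Addition of the acyl anion equivalent to the neopentyl-type ketone may be slow, so that base-promoted aldol closure or aldehyde self-condensation takes over, or facial control at C8 may be incomplete. The fallback sets out from 33 and returns at 34. A reductive ketyl–carbonyl (pinacol) coupling with SmI2 (THF, t-BuOH, −78 °C) forms the same C7–C8 bond and should give (13R)-16,19-bis(tert-butyldiphenylsilyloxy)-9α,13-epoxylabd-14-yne-7,8β-diol F2, the acetyl methyl again preferring the equatorial position. Swern oxidation (oxalyl chloride, DMSO, Et3N, −78 °C) of the secondary C7 alcohol, which leaves the tertiary C8 alcohol untouched and removes the undefined C7 centre, gives 34.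

Step 15. The strongly basic dianion may open the vinyl epoxide in the SN2' sense at C7 or fail to reach the neopentyl-type methylene, and metalation of the allylic alcohol may be incomplete. The fallback sets out from 22 and returns at 27, building the chain by carbonyl olefination instead of epoxide opening. Parikh–Doering oxidation (SO3·pyridine, DMSO, Et3N) gives 19-(tert-butyldiphenylsilyloxy)-9α-hydroxy-12,13,14,15,16-pentanorlabd-7-en-11-al F3. Horner–Wadsworth–Emmons reaction with dimethyl [3-(tert-butyldimethylsilyloxy)-2-oxopropyl]phosphonate (LiCl, i-Pr2NEt, MeCN) gives (11E)-16-(tert-butyldimethylsilyloxy)-19-(tert-butyldiphenylsilyloxy)-9α-hydroxy-14,15-dinorlabda-7,11-dien-13-one F4. Conjugate reduction with [(Ph3P)CuH]6 in wet benzene gives 16-(tert-butyldimethylsilyloxy)-19-(tert-butyldiphenylsilyloxy)-9α-hydroxy-14,15-dinorlabd-7-en-13-one F5. Wittig methylenation (Ph3P=CH2, THF) gives 16-(tert-butyldimethylsilyloxy)-19-(tert-butyldiphenylsilyloxy)-15-norlabda-7,13(14)-dien-9α-ol F6. Selective removal of the primary tert-butyldimethylsilyl ether with pyridinium p-toluenesulfonate in MeOH, which leaves the diphenylsilyl ether in place, gives 27.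

**Further compounds**
F1 | step 7 | methyl (6E)-3-(tert-butyldimethylsilyloxy)-9-[(2S,3R)-3-(tert-butyldiphenylsilyloxymethyl)-3-methyloxiran-2-yl]-7-methylnona-2,6-dienoate (either enol ether geometry) | CC(C)(C)[Si](c1ccccc1)(c1ccccc1)OC[C@@]1(C)O[C@H]1CC/C(C)=C/CCC(O[Si](C)(C)C(C)(C)C)=CC(=O)OC
F2 | step 22 | (13R)-16,19-bis(tert-butyldiphenylsilyloxy)-9α,13-epoxylabd-14-yne-7,8β-diol (C7 undefined) | CC(C)(C)[Si](c1ccccc1)(c1ccccc1)OC[C@@]1(C)CCC[C@@]2(C)[C@H]1CC(O)[C@](C)(O)[C@]21CC[C@](CO[Si](c2ccccc2)(c2ccccc2)C(C)(C)C)(C#C)O1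
F3 | step 15 | 19-(tert-butyldiphenylsilyloxy)-9α-hydroxy-12,13,14,15,16-pentanorlabd-7-en-11-al | CC(C)(C)[Si](c1ccccc1)(c1ccccc1)OC[C@@]1(C)CCC[C@@]2(C)[C@H]1CC=C(C)[C@]2(O)C=O
F4 | step 15 | (11E)-16-(tert-butyldimethylsilyloxy)-19-(tert-butyldiphenylsilyloxy)-9α-hydroxy-14,15-dinorlabda-7,11-dien-13-one | CC(C)(C)[Si](c1ccccc1)(c1ccccc1)OC[C@@]1(C)CCC[C@@]2(C)[C@H]1CC=C(C)[C@]2(O)/C=C/C(=O)CO[Si](C)(C)C(C)(C)C
F5 | step 15 | 16-(tert-butyldimethylsilyloxy)-19-(tert-butyldiphenylsilyloxy)-9α-hydroxy-14,15-dinorlabd-7-en-13-one | CC(C)(C)[Si](c1ccccc1)(c1ccccc1)OC[C@@]1(C)CCC[C@@]2(C)[C@H]1CC=C(C)[C@]2(O)CCC(=O)CO[Si](C)(C)C(C)(C)C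
F6 | step 15 | 16-(tert-butyldimethylsilyloxy)-19-(tert-butyldiphenylsilyloxy)-15-norlabda-7,13(14)-dien-9α-ol | CC(C)(C)[Si](c1ccccc1)(c1ccccc1)OC[C@@]1(C)CCC[C@@]2(C)[C@H]1CC=C(C)[C@]2(O)CCC(=C)CO[Si](C)(C)C(C)(C)C
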